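**Retrosynthetic overview**
- The umbelliferyl ether is cut last (Mitsunobu at the primary allylic carbon of the side chain). The oxolane ring is then opened at O6–C5, leaving a C4=C5 alkene and a C7 carbinol (iodoetherification in the forward sense).
- The route rests on one feature of the 6-oxabicyclo[3.2.1]octane: the quaternary C1 (CH3 and C7H2–O6) is bonded to the chain-bearing methine C8. With C7 as an aldehyde, O=C7–C1–C8–C5=C4 is a γ,δ-unsaturated aldehyde, the retron of a Claisen rearrangement.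
- Breaking C1–C8 and joining the C7 oxygen to C4 gives a trans-2-alkenyl-4-silyloxy-5-methyl-3,4-dihydro-2H-pyran that already holds the whole side chain.
- The pyran comes from a catalytic asymmetric hetero-Diels–Alder reaction of the enal of geranyl acetate with a silyloxydiene, then Luche reduction and Mitsunobu inversion.
- Ring order: dihydropyran (temporary), then carbocycle C1–C2–C3–C4–C5–C8 by ring contraction, then oxolane C1–C7–O6–C5–C8 by etherification.

Key step: step 8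

Remark: the (S) ligand in step 3 is chosen on the assumption that the BINOL–titanium catalyst adds the diene to the Si face of the enal, as in its allylations and aldol additions of aldehydes; if the pyranone of step 3 shows the opposite sense, (R)-BINOL is used and nothing else changes. TBS = tert-butyldimethylsilyl.

**Route**

Step 1
Reactants: 1 geranyl acetate
Product: 2 (2E,6E)-8-hydroxy-3,7-dimethylocta-2,6-dien-1-yl acetate
Conditions: SeO2 (cat.), tBuOOH, salicylic acid (cat.), CH2Cl2, rt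
Reagents that add atoms: tert-butyl hydroperoxide CC(C)(C)OO (net oxygen source; the oxygen is passed on by catalytic selenium dioxide O=[Se]=O)
Why: Catalytic SeO2 allylic oxidation (ene reaction, then [2,3]-sigmatropic shift) should attack the (E)-methyl group of the electron-rich terminal alkene, leave the acetate-deactivated 2,3-alkene alone and return the E geometry.

Step 2
Reactants: 2 (2E,6E)-8-hydroxy-3,7-dimethylocta-2,6-dien-1-yl acetate
Product: 3 (2E,6E)-3,7-dimethyl-8-oxoocta-2,6-dien-1-yl acetate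
Conditions: MnO2 (excess), CH2Cl2, rt
Reagents that add atoms: none
Why: MnO2 oxidises allylic alcohols selectively to enals and should leave the acetate and both E alkenes unchanged.

Step 3
Reactants: 3 (2E,6E)-3,7-dimethyl-8-oxoocta-2,6-dien-1-yl acetate; 4 (E)-1-methoxy-2-methyl-3-(trimethylsilyloxy)buta-1,3-diene
Product: 6 (2E,6E)-3-methyl-7-[(2S)-5-methyl-4-oxo-3,4-dihydro-2H-pyran-2-yl]octa-2,6-dien-1-yl acetate, via silylated aldol adduct 5 (not isolated)
Conditions: Ti(OiPr)4 (10 mol %), (S)-BINOL (20 mol %), 4 Å MS, Et2O, −20 °C; then CF3CO2H, CH2Cl2, 0 °C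
Reagents that add atoms: none
Why: BINOL–titanium-catalysed Mukaiyama aldol addition of the silyloxydiene to the enal, followed by acid-induced oxa-Michael closure with loss of methanol (a formal hetero-Diels–Alder reaction), should build the dihydropyranone, the chiral titanium complex directing the diene to the Si face of the aldehyde and so setting the (S) centre at pyran C2.

Step 4
Reactants: 6 (2E,6E)-3-methyl-7-[(2S)-5-methyl-4-oxo-3,4-dihydro-2H-pyran-2-yl]octa-2,6-dien-1-yl acetate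
Product: 7 (2E,6E)-7-[(2S,4S)-4-hydroxy-5-methyl-3,4-dihydro-2H-pyran-2-yl]-3-methylocta-2,6-dien-1-yl acetate (2,4-cis)
Conditions: NaBH4, CeCl3·7H2O, MeOH, −78 to −40 °C
Reagents that add atoms: none
Why: In this Luche 1,2-reduction hydride should add axially to the half-chair that carries the C2 substituent pseudo-equatorially, so the C4 carbinol forms cis to it while the acetate survives at low temperature.

Step 5
Reactants: 7 (2E,6E)-7-[(2S,4S)-4-hydroxy-5-methyl-3,4-dihydro-2H-pyran-2-yl]-3-methylocta-2,6-dien-1-yl acetate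
Product: 8 (2S,4R)-2-[(2E,6E)-8-acetoxy-6-methylocta-2,6-dien-2-yl]-5-methyl-3,4-dihydro-2H-pyran-4-yl 4-nitrobenzoate (2,4-trans)
Conditions: 4-O2NC6H4CO2H, PPh3, DIAD, toluene, −20 to 0 °C
Reagents that add atoms: 4-nitrobenzoic acid O=C(O)c1ccc(cc1)[N+](=O)[O-]
Why: Mitsunobu esterification should displace the activated allylic hydroxyl by carboxylate with SN2 inversion and so turn C4 into the trans (4R) centre, low temperature and the strongly acidic nitrobenzoic acid favouring direct over allylic substitution.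

Step 6
Reactants: 8 (2S,4R)-2-[(2E,6E)-8-acetoxy-6-methylocta-2,6-dien-2-yl]-5-methyl-3,4-dihydro-2H-pyran-4-yl 4-nitrobenzoate
Product: 9 (2E,6E)-7-[(2S,4R)-4-hydroxy-5-methyl-3,4-dihydro-2H-pyran-2-yl]-3-methylocta-2,6-dien-1-ol
Conditions: K2CO3 (cat.), MeOH, 0 °C to rt
Reagents that add atoms: none
Why: Base-catalysed transesterification with methanol should remove both esters in one operation, so no discrimination between two esters is needed and the acid-sensitive enol ether stays in basic medium.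

Step 7
Reactants: 9 (2E,6E)-7-[(2S,4R)-4-hydroxy-5-methyl-3,4-dihydro-2H-pyran-2-yl]-3-methylocta-2,6-dien-1-ol
Product: 10 (2S,4R)-4-(TBS-oxy)-2-[(2E,6E)-8-(TBS-oxy)-6-methylocta-2,6-dien-2-yl]-5-methyl-3,4-dihydro-2H-pyran
Conditions: TBSCl (3 equiv), imidazole, DMAP (cat.), DMF, rt
Reagents that add atoms: tert-butyldimethylsilyl chloride CC(C)(C)[Si](C)(C)Cl
Why: Standard silylation of the primary and the secondary allylic hydroxyl under non-acidic conditions should give an ester-free substrate that cannot undergo acyloxy shift or lose acetic acid on heating.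

Step 8
Reactants: 10 (2S,4R)-4-(TBS-oxy)-2-[(2E,6E)-8-(TBS-oxy)-6-methylocta-2,6-dien-2-yl]-5-methyl-3,4-dihydro-2H-pyran
Product: 11 (1S,2S,6R)-6-(TBS-oxy)-2-[(3E)-5-(TBS-oxy)-3-methylpent-3-en-1-yl]-1,3-dimethylcyclohex-3-ene-1-carbaldehyde
Conditions: 1,2-Cl2C6H4 (degassed), Et3N (1 mol %), base-washed sealed tube, 220 °C
Reagents that add atoms: none
Why: The array C6=C5–O1–C2–C(CH3)=CH of 10 (pyran numbering) is an allyl vinyl ether, and heating should drive a concerted suprafacial [3,3]-sigmatropic (Claisen) shift that bonds pyran C5 to the alkene terminus (C1–C8 of the target), breaks O1–C2 and releases C6 as the aldehyde, which is the known thermal ring contraction of 2-alkenyl-3,4-dihydro-2H-pyrans to cyclohex-3-ene-1-carbaldehydes. The six-membered carbocycle (pyran C2 to C5 plus the two alkene carbons) is closed by this pericyclic C–C bond formation across the pyran, the two-carbon C3–C4 tether forcing the six-atom array into a boat inside a bicyclo[2.2.2]octane-like transition state. The quaternary centre is set by the pyran C2 stereocentre, because the tethered alkene can reach the enol ether only from the face on which it sits, and the adjacent methine is set by the E alkene geometry within the enforced boat, which places the side chain cis to the formyl group. The silyloxy centre is not touched and, being trans to the alkenyl group, ends cis to the formyl group and points away from the approaching alkene. The step needs the pericyclic path to outrun acid-induced ionisation of the allylic silyloxy enol ether and thermal change of the remote trisubstituted alkene, which base-treated glassware, a trace of amine and the absence of ester groups should secure.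

Step 9
Reactants: 11 (1S,2S,6R)-6-(TBS-oxy)-2-[(3E)-5-(TBS-oxy)-3-methylpent-3-en-1-yl]-1,3-dimethylcyclohex-3-ene-1-carbaldehyde
Product: 12 [(1R,2S,6R)-6-(TBS-oxy)-2-[(3E)-5-(TBS-oxy)-3-methylpent-3-en-1-yl]-1,3-dimethylcyclohex-3-en-1-yl]methanol
Conditions: NaBH4, EtOH, 0 °C
Reagents that add atoms: none
Why: Borohydride reduction of the neopentyl aldehyde, which has no α-hydrogen and cannot epimerise, should give the C7 carbinol.

Step 10
Reactants: 12 [(1R,2S,6R)-6-(TBS-oxy)-2-[(3E)-5-(TBS-oxy)-3-methylpent-3-en-1-yl]-1,3-dimethylcyclohex-3-en-1-yl]methanol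
Product: 13 (1R,2R,4R,5R,8R)-2-(TBS-oxy)-8-[(3E)-5-(TBS-oxy)-3-methylpent-3-en-1-yl]-4-iodo-1,5-dimethyl-6-oxabicyclo[3.2.1]octane
Conditions: NIS (1.1 equiv), NaHCO3, MeCN, −20 to 0 °C, dark
Reagents that add atoms: N-iodosuccinimide O=C1CCC(=O)N1I
Why: In this iodoetherification (the ether counterpart of the iodolactonisation of cyclohex-3-enecarboxylic acids) the C7 hydroxyl, axial on C1, should open the iodonium ion of the ring alkene at the tertiary C5 in a 5-exo, trans-diaxial manner, so O6 arrives on the face that carries C7 and fixes C5, while the iodonium ion of the side-chain alkene has no internal nucleophile and reverts.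

Step 11
Reactants: 13 (1R,2R,4R,5R,8R)-2-(TBS-oxy)-8-[(3E)-5-(TBS-oxy)-3-methylpent-3-en-1-yl]-4-iodo-1,5-dimethyl-6-oxabicyclo[3.2.1]octane
Product: 14 (1R,2R,5S,8R)-2-(TBS-oxy)-8-[(3E)-5-(TBS-oxy)-3-methylpent-3-en-1-yl]-1,5-dimethyl-6-oxabicyclo[3.2.1]octane
Conditions: Bu3SnH (0.2 M), AIBN (cat.), toluene, 80 °C
Reagents that add atoms: none
Why: Radical chain deiodination with Bu3SnH should remove the secondary iodide, hydrogen transfer at this concentration outpacing the slow 6-exo addition of the C4 radical to the side-chain alkene, and the iodine-bearing stereocentre disappears.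

Step 12
Reactants: 14 (1R,2R,5S,8R)-2-(TBS-oxy)-8-[(3E)-5-(TBS-oxy)-3-methylpent-3-en-1-yl]-1,5-dimethyl-6-oxabicyclo[3.2.1]octane
Product: 15 (1R,2R,5S,8R)-8-[(3E)-5-hydroxy-3-methylpent-3-en-1-yl]-1,5-dimethyl-6-oxabicyclo[3.2.1]octan-2-ol
Conditions: TBAF (4 equiv), THF, rt to 45 °C
Reagents that add atoms: none
Why: Fluoride-induced desilylation should cleave both silyl ethers while the tertiary bicyclic ether and the alkene are inert.

Step 13
Reactants: 15 (1R,2R,5S,8R)-8-[(3E)-5-hydroxy-3-methylpent-3-en-1-yl]-1,5-dimethyl-6-oxabicyclo[3.2.1]octan-2-ol; 16 umbelliferone (7-hydroxy-2H-chromen-2-one)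
Product: 17 7-{[(2E)-5-[(1R,2R,5S,8R)-2-hydroxy-1,5-dimethyl-6-oxabicyclo[3.2.1]octan-8-yl]-3-methylpent-2-en-1-yl]oxy}-2H-chromen-2-one (CNP0178104.1)
Conditions: PPh3, DIAD, THF, 0 °C to rt
Reagents that add atoms: none
Why: In this Mitsunobu etherification the acidic phenol should be alkylated on oxygen at the activated primary allylic carbinol by SN2 displacement with the E alkene retained, while the secondary C2 hydroxyl next to the quaternary C1 is too hindered to be activated.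

**Compound list**
1 | geranyl acetate | CC(C)=CCC/C(C)=C/COC(C)=O | starting material
2 | (2E,6E)-8-hydroxy-3,7-dimethylocta-2,6-dien-1-yl acetate | CC(=O)OC/C=C(\C)CC/C=C(\C)CO | intermediate
3 | (2E,6E)-3,7-dimethyl-8-oxoocta-2,6-dien-1-yl acetate | CC(=O)OC/C=C(\C)CC/C=C(\C)C=O | intermediate
4 | (E)-1-methoxy-2-methyl-3-(trimethylsilyloxy)buta-1,3-diene | CO/C=C(\C)C(=C)O[Si](C)(C)C | starting material
5 | (2E,6E,8S,11E)-12-methoxy-3,7,11-trimethyl-10-oxo-8-(trimethylsilyloxy)dodeca-2,6,11-trien-1-yl acetate (silylated aldol adduct) | CO/C=C(\C)C(=O)C[C@H](O[Si](C)(C)C)/C(C)=C/CC/C(C)=C/COC(C)=O | intermediate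
6 | (2E,6E)-3-methyl-7-[(2S)-5-methyl-4-oxo-3,4-dihydro-2H-pyran-2-yl]octa-2,6-dien-1-yl acetate | CC(=O)OC/C=C(\C)CC/C=C(\C)[C@@H]1CC(=O)C(C)=CO1 | intermediate
7 | (2E,6E)-7-[(2S,4S)-4-hydroxy-5-methyl-3,4-dihydro-2H-pyran-2-yl]-3-methylocta-2,6-dien-1-yl acetate | CC(=O)OC/C=C(\C)CC/C=C(\C)[C@@H]1C[C@H](O)C(C)=CO1 | intermediate
8 | (2S,4R)-2-[(2E,6E)-8-acetoxy-6-methylocta-2,6-dien-2-yl]-5-methyl-3,4-dihydro-2H-pyran-4-yl 4-nitrobenzoate | CC(=O)OC/C=C(\C)CC/C=C(\C)[C@@H]1C[C@@H](OC(=O)c2ccc(cc2)[N+](=O)[O-])C(C)=CO1 | intermediate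
9 | (2E,6E)-7-[(2S,4R)-4-hydroxy-5-methyl-3,4-dihydro-2H-pyran-2-yl]-3-methylocta-2,6-dien-1-ol | OC/C=C(\C)CC/C=C(\C)[C@@H]1C[C@@H](O)C(C)=CO1 | intermediate
10 | (2S,4R)-4-(TBS-oxy)-2-[(2E,6E)-8-(TBS-oxy)-6-methylocta-2,6-dien-2-yl]-5-methyl-3,4-dihydro-2H-pyran | CC(C)(C)[Si](C)(C)OC/C=C(\C)CC/C=C(\C)[C@@H]1C[C@@H](O[Si](C)(C)C(C)(C)C)C(C)=CO1 | intermediate
11 | (1S,2S,6R)-6-(TBS-oxy)-2-[(3E)-5-(TBS-oxy)-3-methylpent-3-en-1-yl]-1,3-dimethylcyclohex-3-ene-1-carbaldehyde | CC(C)(C)[Si](C)(C)OC/C=C(\C)CC[C@H]1C(C)=CC[C@@H](O[Si](C)(C)C(C)(C)C)[C@@]1(C)C=O | intermediate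
12 | [(1R,2S,6R)-6-(TBS-oxy)-2-[(3E)-5-(TBS-oxy)-3-methylpent-3-en-1-yl]-1,3-dimethylcyclohex-3-en-1-yl]methanol | CC(C)(C)[Si](C)(C)OC/C=C(\C)CC[C@H]1C(C)=CC[C@@H](O[Si](C)(C)C(C)(C)C)[C@@]1(C)CO | intermediate
13 | (1R,2R,4R,5R,8R)-2-(TBS-oxy)-8-[(3E)-5-(TBS-oxy)-3-methylpent-3-en-1-yl]-4-iodo-1,5-dimethyl-6-oxabicyclo[3.2.1]octane | C/C(=C\CO[Si](C)(C)C(C)(C)C)CC[C@@H]1[C@]2(C)CO[C@@]1(C)[C@H](I)C[C@H]2O[Si](C)(C)C(C)(C)C | intermediate
14 | (1R,2R,5S,8R)-2-(TBS-oxy)-8-[(3E)-5-(TBS-oxy)-3-methylpent-3-en-1-yl]-1,5-dimethyl-6-oxabicyclo[3.2.1]octane | C/C(=C\CO[Si](C)(C)C(C)(C)C)CC[C@@H]1[C@]2(C)CO[C@@]1(C)CC[C@H]2O[Si](C)(C)C(C)(C)C | intermediate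
15 | (1R,2R,5S,8R)-8-[(3E)-5-hydroxy-3-methylpent-3-en-1-yl]-1,5-dimethyl-6-oxabicyclo[3.2.1]octan-2-ol | C/C(=C\CO)CC[C@@H]1[C@]2(C)CO[C@@]1(C)CC[C@H]2O | intermediate
16 | umbelliferone (7-hydroxy-2H-chromen-2-one) | O=c1ccc2ccc(O)cc2o1 | starting material
17 | 7-{[(2E)-5-[(1R,2R,5S,8R)-2-hydroxy-1,5-dimethyl-6-oxabicyclo[3.2.1]octan-8-yl]-3-methylpent-2-en-1-yl]oxy}-2H-chromen-2-one | C/C(=C\COc1ccc2ccc(=O)oc2c1)CC[C@@H]1[C@]2(C)CO[C@@]1(C)CC[C@H]2O | target

Total step count: 13. Longest linear sequence: 13 steps (1 to 17).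

**Steps most likely to fail**

Step 8. The hindered boat rearrangement, which joins a fully substituted enol ether carbon to a trisubstituted alkene terminus, may be too slow, so that ionisation of the allylic silyloxy enol ether or thermal degradation takes over before the C–C bond forms. The fallback is the ester-enolate version of the same ring contraction, which runs far below this temperature; it sets out from 10 and comes back at 12.
- The enol ether of 10 is hydrated (PPh3·HBr cat., wet THF) to the lactol (4R,6S)-4-(TBS-oxy)-6-[(2E,6E)-8-(TBS-oxy)-6-methylocta-2,6-dien-2-yl]-3-methyltetrahydro-2H-pyran-2-ol F1.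
- F1 is oxidised (PhI(OAc)2, TEMPO cat., CH2Cl2) to the δ-lactone (4R,6S)-4-(TBS-oxy)-6-[(2E,6E)-8-(TBS-oxy)-6-methylocta-2,6-dien-2-yl]-3-methyltetrahydro-2H-pyran-2-one F2.
- F2 is enolised with LiN(iPr)2 in the presence of TBSCl (internal quench, THF/HMPA, −78 °C, to limit β-elimination of silyloxide) to the cyclic silyl ketene acetal (2S,4R)-4,6-bis(TBS-oxy)-2-[(2E,6E)-8-(TBS-oxy)-6-methylocta-2,6-dien-2-yl]-5-methyl-3,4-dihydro-2H-pyran F3.
- Warming F3 in toluene (80–110 °C) should effect the Ireland–Claisen shift through the same tether-enforced boat to the silyl ester tert-butyldimethylsilyl (1S,2S,6R)-6-(TBS-oxy)-2-[(3E)-5-(TBS-oxy)-3-methylpent-3-en-1-yl]-1,3-dimethylcyclohex-3-ene-1-carboxylate F4.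
- LiAlH4 in Et2O reduces F4 to 12.

Step 5. The activated allylic hydroxyl may ionise with help from the ring oxygen, so that carboxylate adds at the acetal carbon (allylic transposition) or the ester forms with partial retention. The fallback makes the transposition the productive path through a sulfoxide–sulfenate rearrangement; it sets out from 7 and comes back at 9.
- 7 is acetylated (Ac2O, pyridine) to the cis diacetate (2S,4S)-2-[(2E,6E)-8-acetoxy-6-methylocta-2,6-dien-2-yl]-5-methyl-3,4-dihydro-2H-pyran-4-yl acetate F5.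
- Ferrier-type substitution with thiophenol (BF3·OEt2 cat., CH2Cl2, −78 °C) should give the 2,6-trans thioacetal (2E,6E)-3-methyl-7-[(2S,6R)-5-methyl-6-(phenylsulfanyl)-3,6-dihydro-2H-pyran-2-yl]octa-2,6-dien-1-yl acetate F6.
- Oxidation with mCPBA (1 equiv, −78 °C) gives the sulfoxide (2E,6E)-3-methyl-7-[(2S,6R)-5-methyl-6-(phenylsulfinyl)-3,6-dihydro-2H-pyran-2-yl]octa-2,6-dien-1-yl acetate F7.
- With piperidine in THF at rt, F7 should undergo the suprafacial [2,3]-shift and sulfenate cleavage, placing oxygen on C4 on the face that carried sulfur, to give the trans alcohol (2E,6E)-7-[(2S,4R)-4-hydroxy-5-methyl-3,4-dihydro-2H-pyran-2-yl]-3-methylocta-2,6-dien-1-yl acetate F8.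
- Methanolysis of F8 (K2CO3, MeOH) gives 9.

Step 3. Facial discrimination by the titanium catalyst may be poor with the α-branched enal and the methyl-substituted diene, giving material of low enantiomeric purity. The fallback replaces asymmetric catalysis by a racemic synthesis and an enzymatic kinetic resolution; it sets out from 3 and 4 and comes back at 7.
- BF3·OEt2 (CH2Cl2, −78 °C) gives the racemic silylated aldol adduct 12-methoxy-3,7,11-trimethyl-10-oxo-8-(trimethylsilyloxy)dodeca-2,6,11-trien-1-yl acetate F9, not isolated.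
- CF3CO2H closes F9 to the racemic pyranone (2E,6E)-3-methyl-7-(5-methyl-4-oxo-3,4-dihydro-2H-pyran-2-yl)octa-2,6-dien-1-yl acetate F10.
- Luche reduction as in step 4 gives the racemic cis alcohol (2E,6E)-7-(cis-4-hydroxy-5-methyl-3,4-dihydro-2H-pyran-2-yl)-3-methylocta-2,6-dien-1-yl acetate F11.
- Lipase PS with vinyl acetate in tBuOMe should, by the usual lipase preference for the (R)-carbinol of 2-substituted cycloalk-2-enols, acetylate the (2R,4R) enantiomer to (2R,4R)-2-[(2E,6E)-8-acetoxy-6-methylocta-2,6-dien-2-yl]-5-methyl-3,4-dihydro-2H-pyran-4-yl acetate F12; the unreacted (2S,4S) alcohol 7 is separated by chromatography.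

**Further compounds**
F1 | step 8 | (4R,6S)-4-(TBS-oxy)-6-[(2E,6E)-8-(TBS-oxy)-6-methylocta-2,6-dien-2-yl]-3-methyltetrahydro-2H-pyran-2-ol (mixture at C2 and C3) | CC(C)(C)[Si](C)(C)OC/C=C(\C)CC/C=C(\C)[C@@H]1C[C@@H](O[Si](C)(C)C(C)(C)C)C(C)C(O)O1
F2 | step 8 | (4R,6S)-4-(TBS-oxy)-6-[(2E,6E)-8-(TBS-oxy)-6-methylocta-2,6-dien-2-yl]-3-methyltetrahydro-2H-pyran-2-one (mixture at C3) | CC(C)(C)[Si](C)(C)OC/C=C(\C)CC/C=C(\C)[C@@H]1C[C@@H](O[Si](C)(C)C(C)(C)C)C(C)C(=O)O1
F3 | step 8 | (2S,4R)-4,6-bis(TBS-oxy)-2-[(2E,6E)-8-(TBS-oxy)-6-methylocta-2,6-dien-2-yl]-5-methyl-3,4-dihydro-2H-pyran | CC(C)(C)[Si](C)(C)OC/C=C(\C)CC/C=C(\C)[C@@H]1C[C@@H](O[Si](C)(C)C(C)(C)C)C(C)=C(O[Si](C)(C)C(C)(C)C)O1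
F4 | step 8 | tert-butyldimethylsilyl (1S,2S,6R)-6-(TBS-oxy)-2-[(3E)-5-(TBS-oxy)-3-methylpent-3-en-1-yl]-1,3-dimethylcyclohex-3-ene-1-carboxylate | CC(C)(C)[Si](C)(C)OC/C=C(\C)CC[C@H]1C(C)=CC[C@@H](O[Si](C)(C)C(C)(C)C)[C@@]1(C)C(=O)O[Si](C)(C)C(C)(C)C
F5 | step 5 | (2S,4S)-2-[(2E,6E)-8-acetoxy-6-methylocta-2,6-dien-2-yl]-5-methyl-3,4-dihydro-2H-pyran-4-yl acetate | CC(=O)OC/C=C(\C)CC/C=C(\C)[C@@H]1C[C@H](OC(C)=O)C(C)=CO1
F6 | step 5 | (2E,6E)-3-methyl-7-[(2S,6R)-5-methyl-6-(phenylsulfanyl)-3,6-dihydro-2H-pyran-2-yl]octa-2,6-dien-1-yl acetate | CC(=O)OC/C=C(\C)CC/C=C(\C)[C@@H]1CC=C(C)[C@@H](Sc2ccccc2)O1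
F7 | step 5 | (2E,6E)-3-methyl-7-[(2S,6R)-5-methyl-6-(phenylsulfinyl)-3,6-dihydro-2H-pyran-2-yl]octa-2,6-dien-1-yl acetate (mixture at sulfur) | CC(=O)OC/C=C(\C)CC/C=C(\C)[C@@H]1CC=C(C)[C@@H](S(=O)c2ccccc2)O1
F8 | step 5 | (2E,6E)-7-[(2S,4R)-4-hydroxy-5-methyl-3,4-dihydro-2H-pyran-2-yl]-3-methylocta-2,6-dien-1-yl acetate | CC(=O)OC/C=C(\C)CC/C=C(\C)[C@@H]1C[C@@H](O)C(C)=CO1
F9 | step 3 | racemic (2E,6E,11E)-12-methoxy-3,7,11-trimethyl-10-oxo-8-(trimethylsilyloxy)dodeca-2,6,11-trien-1-yl acetate | CO/C=C(\C)C(=O)CC(O[Si](C)(C)C)/C(C)=C/CC/C(C)=C/COC(C)=O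
F10 | step 3 | racemic (2E,6E)-3-methyl-7-(5-methyl-4-oxo-3,4-dihydro-2H-pyran-2-yl)octa-2,6-dien-1-yl acetate | CC(=O)OC/C=C(\C)CC/C=C(\C)C1CC(=O)C(C)=CO1
F11 | step 3 | racemic (2E,6E)-7-(cis-4-hydroxy-5-methyl-3,4-dihydro-2H-pyran-2-yl)-3-methylocta-2,6-dien-1-yl acetate (both enantiomers written) | CC(=O)OC/C=C(\C)CC/C=C(\C)[C@@H]1C[C@H](O)C(C)=CO1.CC(=O)OC/C=C(\C)CC/C=C(\C)[C@H]1C[C@@H](O)C(C)=CO1
F12 | step 3 | (2R,4R)-2-[(2E,6E)-8-acetoxy-6-methylocta-2,6-dien-2-yl]-5-methyl-3,4-dihydro-2H-pyran-4-yl acetate | CC(=O)OC/C=C(\C)CC/C=C(\C)[C@H]1C[C@@H](OC(C)=O)C(C)=CO1
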